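## Retrosynthetic overview

1. The methylcyclohexene (C1 carries the methyl, C3 the stilbene aryl, C4 the aroyl group, C5 the 2,4-dihydroxyphenyl group; all-trans, 3R,4R,5S) is the only ring to build. It is opened by a retro-[4+2] at C3–C4 and C5–C6 into (E)-2,2',4,4'-tetrahydroxychalcone and a dehydroprenyl oxyresveratrol diene, the same pair the mulberry tree joins.
2. The cycloaddition is the last step, run on both polyphenols without any protecting group by an exo-selective Diels–Alderase, so all three stereocentres are set in the single ring-forming event.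
3. Diene: aryl–dienyl Suzuki disconnection to a bromo-oxyresveratrol and an (E)-dienylboronate; the stilbene C=C comes from a decarboxylative Knoevenagel condensation.
4. Chalcone: aldol disconnection to two resorcinol carbonyl compounds, carried out through a flavylium (pyrylium) ring that is closed in acid and reopened with hydroxide.
5. Ring order: transient pyrylium ring (step 1, opened again in the same flask), then the cyclohexene (step 5).

Assumption: the exo-selective Morus alba Diels–Alderase MaDA-3 is taken as an accessible biocatalyst; its heterologous expression and purification are not counted as synthetic steps.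

## Route

Step 1
Reactants: 1 resacetophenone (2,4-dihydroxyacetophenone); 2 β-resorcylaldehyde (2,4-dihydroxybenzaldehyde)
Product: 4 (E)-2,2',4,4'-tetrahydroxychalcone, via flavylium chloride 3 (not isolated)
Conditions: HCl (g), EtOAc, 0 °C to rt, 24 h; evaporate; 1 M aq NaOH (pH 12), rt, dark, 3 h; then 1 M aq HCl to pH 6
Reagents that add atoms: sodium hydroxide, [Na+].[OH-]
Why: Acid-catalysed Claisen–Schmidt (aldol) condensation of an ortho-hydroxybenzaldehyde is pulled forward by cyclodehydration to the 2-arylchromenylium salt 3, so the two electron-rich partners condense without protection, and hydroxide addition at C2 then opens the hemiketal and lets the cis-chalcone relax to the thermodynamically preferred E-chalcone phenolate, which is kinetically stable after neutralisation in the dark; no stereocentre is formed.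

Step 2
Reactants: 5 bromoaldehyde (5-bromo-2,4-dihydroxybenzaldehyde); 6 arylacetic acid (3,5-dihydroxyphenylacetic acid)
Product: 8 bromostilbene 4-bromo-6-[(E)-2-(3,5-dihydroxyphenyl)ethenyl]benzene-1,3-diol, via acrylic acid 7 (not isolated)
Conditions: piperidine (3 equiv), 1-methylimidazole (1 equiv), PEG-200, microwave, 160 °C, 20 min; dilute aq HCl work-up
Reagents that add atoms: none
Why: Amine-mediated Knoevenagel condensation (modified Perkin reaction) gives the alpha-aryl cinnamic acid 7, whose para-hydroxy group allows tautomerisation to a quinone methide that loses CO2 at 160 °C and reprotonates to the thermodynamically favoured E-stilbene, while the C–Br bond is inert to these conditions; no stereocentre is formed.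

Step 3
Reactants: 9 enyne (2-methylbut-1-en-3-yne); 10 pinacolborane (4,4,5,5-tetramethyl-1,3,2-dioxaborolane)
Product: 11 dienylboronate (E)-4,4,5,5-tetramethyl-2-(3-methylbuta-1,3-dien-1-yl)-1,3,2-dioxaborolane
Conditions: Cp2Zr(H)Cl (5 mol%), Et3N (10 mol%), neat, sealed tube, 60 °C, 16 h; bulb-to-bulb distillation
Reagents that add atoms: none
Why: Zirconocene-hydride-catalysed hydroboration of a terminal alkyne (hydrozirconation, then zirconium-to-boron transmetalation) adds H–B syn and anti-Markovnikov, so only the E-alkenylboronate forms and the 1,1-disubstituted alkene is left alone.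

Step 4
Reactants: 8 bromostilbene; 11 dienylboronate
Product: 12 diene 4-[(E)-2-(3,5-dihydroxyphenyl)ethenyl]-6-[(E)-3-methylbuta-1,3-dien-1-yl]benzene-1,3-diol
Conditions: Pd(OAc)2 (5 mol%), SPhos (2-dicyclohexylphosphino-2',6'-dimethoxybiphenyl, 10 mol%), K3PO4 (5 equiv), degassed 1,4-dioxane/H2O 4:1, 70 °C, 4 h, argon; pH 7 buffer work-up, used at once
Reagents that add atoms: none
Why: Suzuki–Miyaura cross-coupling, in which zerovalent palladium carrying the electron-rich biaryl phosphine inserts into the deactivated C–Br bond even with the phenols present as phenoxides, and transmetalation and reductive elimination proceed with retention so both E alkenes are kept, while the basic, acid-free medium avoids cyclisation of the ortho-hydroxy diene to a chromene; no stereocentre is formed.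

Step 5
Reactants: 4 (E)-2,2',4,4'-tetrahydroxychalcone; 12 diene
Product: 13 target (2,4-dihydroxyphenyl)[(1R,2R,6S)-6-(2,4-dihydroxyphenyl)-2-{5-[(E)-2-(3,5-dihydroxyphenyl)ethenyl]-2,4-dihydroxyphenyl}-4-methylcyclohex-3-en-1-yl]methanone
Conditions: exo-selective Morus alba Diels–Alderase MaDA-3 (recombinant, FAD-bound, 0.5 mol%), 20 mM Tris-HCl pH 8.0, 5 vol% DMSO, 37 °C, argon, dark, 12 h; EtOAc extraction, reversed-phase chromatography
Reagents that add atoms: none
Why: Enzyme-catalysed intermolecular Diels–Alder [4+2] cycloaddition between the unprotected E-diene and the E-chalcone, the natural substrate pair of this enzyme family; the concerted step turns the E-alkene of 4 into the trans C4/C5 relationship, the exo-selective pocket (aroyl group pointing away from the diene) makes C3/C4 trans, and the enzyme exposes one dienophile face only, which gives 3R,4R,5S, while the uncatalysed background reaction is negligible at 37 °C.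

## Compound list

1 | 2,4-dihydroxyacetophenone | CC(=O)c1ccc(O)cc1O | starting material
2 | 2,4-dihydroxybenzaldehyde | O=Cc1ccc(O)cc1O | starting material
3 | 7-hydroxy-2-(2,4-dihydroxyphenyl)chromenylium chloride (flavylium chloride) | [Cl-].Oc1ccc(-c2ccc3ccc(O)cc3[o+]2)c(O)c1 | intermediate
4 | (E)-2,2',4,4'-tetrahydroxychalcone, (E)-1,3-bis(2,4-dihydroxyphenyl)prop-2-en-1-one | O=C(/C=C/c1ccc(O)cc1O)c1ccc(O)cc1O | intermediate
5 | 5-bromo-2,4-dihydroxybenzaldehyde | O=Cc1cc(Br)c(O)cc1O | starting material
6 | 3,5-dihydroxyphenylacetic acid | OC(=O)Cc1cc(O)cc(O)c1 | starting material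
7 | (E)-3-(5-bromo-2,4-dihydroxyphenyl)-2-(3,5-dihydroxyphenyl)prop-2-enoic acid | OC(=O)/C(c1cc(O)cc(O)c1)=C/c1cc(Br)c(O)cc1O | intermediate
8 | 4-bromo-6-[(E)-2-(3,5-dihydroxyphenyl)ethenyl]benzene-1,3-diol | Oc1cc(O)cc(/C=C/c2cc(Br)c(O)cc2O)c1 | intermediate
9 | 2-methylbut-1-en-3-yne | C=C(C)C#C | starting material
10 | pinacolborane | CC1(C)OBOC1(C)C | starting material
11 | (E)-4,4,5,5-tetramethyl-2-(3-methylbuta-1,3-dien-1-yl)-1,3,2-dioxaborolane | CC(=C)/C=C/B1OC(C)(C)C(C)(C)O1 | intermediate
12 | 4-[(E)-2-(3,5-dihydroxyphenyl)ethenyl]-6-[(E)-3-methylbuta-1,3-dien-1-yl]benzene-1,3-diol | CC(=C)/C=C/c1cc(/C=C/c2cc(O)cc(O)c2)c(O)cc1O | intermediate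
13 | (2,4-dihydroxyphenyl)[(1R,2R,6S)-6-(2,4-dihydroxyphenyl)-2-{5-[(E)-2-(3,5-dihydroxyphenyl)ethenyl]-2,4-dihydroxyphenyl}-4-methylcyclohex-3-en-1-yl]methanone (all-trans) | CC1=C[C@@H](c2cc(/C=C/c3cc(O)cc(O)c3)c(O)cc2O)[C@H](C(=O)c2ccc(O)cc2O)[C@@H](c2ccc(O)cc2O)C1 | target

## Step count and risks

Total step count: 5. Longest linear sequence: 3 steps (step 2, step 4, step 5).

**Step 5 (enzymatic cycloaddition).** The risk is that this enzyme homologue accepts the stilbene diene poorly or gives some cis-trans adduct, and that the polyphenols oxidise at pH 8. The fallback sets out from 4 and 12 and comes back at 13.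
- Compound 12 is acetylated (Ac2O, pyridine, 0 °C) to the diene tetraacetate F1.
- Compound 4 is acetylated with three equivalents of Ac2O in pyridine at 0 °C to the 2'-hydroxychalcone triacetate F2; the hydrogen-bonded 2'-hydroxyl stays free.
- F1 and F2 are joined in a Diels–Alder reaction promoted by the chiral borate made from BH3·THF, AcOH and enantiopure 3,3'-diphenyl-2,2'-bi-1-naphthol (VANOL) in THF at rt to 50 °C. The borate chelates the 2'-hydroxy ketone, activates the dienophile and shields one face. Both ligand antipodes are sold, and the one that gives the 4R,5S series is fixed by a test run.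
- The all-trans adduct heptaacetate F3 is purified by chromatography and methanolysed (K2CO3, MeOH, 0 °C to rt) to 13.

**Step 4 (Suzuki coupling on the free tetraphenol).** The risk is slow oxidative addition into the phenoxide-rich bromide and loss of the sensitive free diene. The fallback sets out from 8 and comes back at 12.
- Compound 8 is silylated (TBSCl, imidazole, DMF) to the tetrakis(tert-butyldimethylsilyl) ether F4.
- A Mizoroki–Heck reaction of F4 with 2-methylbut-3-en-2-ol (Pd(OAc)2, P(o-tol)3, NaOAc, DMA, 110 °C) gives the E tertiary allylic alcohol F5.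
- F5 is dehydrated (MsCl, Et3N, CH2Cl2, 0 °C to rt) to the silylated diene F6; with the ortho oxygen capped no chromene can form.
- Buffered fluoride (Bu4NF, AcOH, THF, 0 °C) releases 12.

**Step 2 (decarboxylative Knoevenagel condensation).** The risk is lactonisation of the ortho-hydroxy adduct to a 3-aryl-6-bromo-7-hydroxycoumarin instead of decarboxylation. The fallback sets out from 5 and comes back at 8.
- Commercial 3,5-dihydroxybenzyl alcohol (OCc1cc(O)cc(O)c1) and triphenylphosphine hydrobromide (MeCN, reflux) give (3,5-dihydroxybenzyl)triphenylphosphonium bromide F7.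
- A Wittig reaction of F7 with 5 using excess LiN(SiMe3)2 (6 equiv, THF, −78 to 50 °C) gives 8 together with its Z isomer F8.
- The mixture is converged to 8 by thiyl-radical isomerisation (catalytic (PhS)2, THF, reflux, visible light).

## Further compounds

F1 | step 5 | 4-[(E)-2-(3,5-diacetoxyphenyl)ethenyl]-6-[(E)-3-methylbuta-1,3-dien-1-yl]-1,3-phenylene diacetate (diene tetraacetate) | CC(=C)/C=C/c1cc(/C=C/c2cc(OC(C)=O)cc(OC(C)=O)c2)c(OC(C)=O)cc1OC(C)=O
F2 | step 5 | (E)-2,4,4'-triacetoxy-2'-hydroxychalcone | CC(=O)Oc1ccc(C(=O)/C=C/c2ccc(OC(C)=O)cc2OC(C)=O)c(O)c1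
F3 | step 5 | heptaacetate of 13 with the 2'-hydroxyl of the aroyl ring free, (1R,2R,6S) all-trans | CC1=C[C@@H](c2cc(/C=C/c3cc(OC(C)=O)cc(OC(C)=O)c3)c(OC(C)=O)cc2OC(C)=O)[C@H](C(=O)c2ccc(OC(C)=O)cc2O)[C@@H](c2ccc(OC(C)=O)cc2OC(C)=O)C1
F4 | step 4 | tetrakis(tert-butyldimethylsilyl) ether of 8 | CC(C)(C)[Si](C)(C)Oc1cc(O[Si](C)(C)C(C)(C)C)cc(/C=C/c2cc(Br)c(O[Si](C)(C)C(C)(C)C)cc2O[Si](C)(C)C(C)(C)C)c1
F5 | step 4 | (E)-4-aryl-2-methylbut-3-en-2-ol from F4 (tertiary allylic alcohol, four silyl ethers) | CC(C)(O)/C=C/c1cc(/C=C/c2cc(O[Si](C)(C)C(C)(C)C)cc(O[Si](C)(C)C(C)(C)C)c2)c(O[Si](C)(C)C(C)(C)C)cc1O[Si](C)(C)C(C)(C)C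
F6 | step 4 | tetrakis(tert-butyldimethylsilyl) ether of 12 | CC(=C)/C=C/c1cc(/C=C/c2cc(O[Si](C)(C)C(C)(C)C)cc(O[Si](C)(C)C(C)(C)C)c2)c(O[Si](C)(C)C(C)(C)C)cc1O[Si](C)(C)C(C)(C)C
F7 | step 2 | (3,5-dihydroxybenzyl)triphenylphosphonium bromide | [Br-].Oc1cc(O)cc(C[P+](c2ccccc2)(c2ccccc2)c2ccccc2)c1
F8 | step 2 | 4-bromo-6-[(Z)-2-(3,5-dihydroxyphenyl)ethenyl]benzene-1,3-diol | Oc1cc(O)cc(/C=C\c2cc(Br)c(O)cc2O)c1
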